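## Retrosynthetic overview

1. Numbering used here: CH(CO2Me) = C1, ring CH2 = C2, quaternary C = C3, NCH2 = C4, N = N5, NCH = C6, CH(COiPr) = C7, CH2 = C8, C(CH2OH) = C9, bridge CH = C10, CH2 = C11, CH2 = C12, alkene carbons = C13 and C14 (C14 bonded to C3), allylic CH = C15, CH2 = C16, CH2 = C17. Rings: A (C1, C2, C3, C14, C15), B (C13–C17), C (C3, C4, N5, C6, C10, C9), D (C6–C10), E (C3, C9, C10, C11, C12, C13, C14).
2. Ring A is closed last by aldol condensation (C1–C2), and C1 is set by hydrogenation. Before that, ring E is closed by forming the C3–C14 bond in a palladium-catalysed reductive alkenylation, which also creates the quaternary centre C3 and leaves C4 at the amine oxidation level.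
3. Enabling feature: in the precursor, C3 is the nucleophilic α-carbon of a vinylogous formamide (N5–C4=C3–C2H=O) inside ring C of a 2-azabicyclo[3.2.1]octene (rings C and D). The C10–C11–C12 chain is held syn to the N5–C4–C3 bridge, so the bromoalkene carbon C14 of ring B sits directly above C3.
4. Ring C comes from methylamine (aza-Michael addition, enamine condensation) and a Vilsmeier formylation (C2). Ring D comes from oxidative cleavage and aldol ring contraction of a temporary cyclohexene made by an enantioselective Diels–Alder reaction (C9, C10). Ring B comes from 3-ethoxycyclopent-2-en-1-one, with C15 set by asymmetric copper hydride reduction.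
5. Order of ring formation: B, temporary cyclohexene, D, C, E (key step), A.

Key step: step 15

Assumption: the sense of induction of the chiral ligand in step 2 and of the chiral oxazaborolidinium catalyst in step 9 is taken as stated; if either proves opposite, its enantiomer is used.

## Route

Step 1
Reactants: 1 3-ethoxycyclopent-2-en-1-one; 2 methyl acetate
Product: 4 methyl 2-(3-oxocyclopent-1-en-1-yl)acetate, via lithium alkoxide 3 (not isolated)
Conditions: LiN(iPr)2, THF, −78 °C, 2; then 1, −78 → 0 °C; then 1 M HCl, rt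
Reagents that add atoms: water O
Why: Stork–Danheiser sequence: 1,2-addition of the ester enolate to the vinylogous ester carbonyl, then acid-induced hydrolysis and dehydration, should transpose the enone and place the CH2CO2Me arm on the future C15.

Step 2
Reactants: 4 methyl 2-(3-oxocyclopent-1-en-1-yl)acetate
Product: 6 methyl 2-[(1S,2S)-2-bromo-3-oxocyclopentyl]acetate, via silyl enol ether 5 (not isolated)
Conditions: Cu(OAc)2·H2O (3 mol %), (R)-DTBM-SEGPHOS (3 mol %), MeSiH(OEt)2, toluene, −30 °C; then NBS, THF, −78 °C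
Reagents that add atoms: N-bromosuccinimide O=C1CCC(=O)N1Br
Why: copper hydride-catalysed asymmetric conjugate reduction of a 3-substituted cyclopentenone should set C15 by ligand control and leave a regiodefined silyl enol ether, whose bromination occurs anti to the C15 substituent (this second centre is removed in step 3).

Step 3
Reactants: 6 methyl 2-[(1S,2S)-2-bromo-3-oxocyclopentyl]acetate
Product: 7 methyl 2-[(1S)-2-bromo-3-(trifluoromethanesulfonyloxy)cyclopent-2-en-1-yl]acetate
Conditions: Tf2O, 2,6-di-tert-butyl-4-methylpyridine, CH2Cl2, −78 → 0 °C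
Reagents that add atoms: trifluoromethanesulfonic anhydride O=S(=O)(OS(=O)(=O)C(F)(F)F)C(F)(F)F
Why: enol triflate formation from an α-bromo ketone should go through the more acidic CHBr position and give the tetrasubstituted 2-bromo enol triflate without touching C15.

Step 4
Reactants: 7 methyl 2-[(1S)-2-bromo-3-(trifluoromethanesulfonyloxy)cyclopent-2-en-1-yl]acetate; 8 3,3-diethoxyprop-1-ene
Product: 10 methyl 2-[(1S)-2-bromo-3-(3,3-diethoxypropyl)cyclopent-2-en-1-yl]acetate, via alkylborane 9 (not isolated)
Conditions: 8, 9-BBN, THF, rt; then 7, PdCl2(dppf) (5 mol %), AsPh3, K3PO4 (aq), DMF, rt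
Reagents that add atoms: none
Why: hydroboration of the terminal alkene followed by B-alkyl Suzuki–Miyaura coupling; 2-bromocycloalkenyl triflates are expected to couple first at the C–OTf bond, so the C14–Br bond should be kept for step 15.

Step 5
Reactants: 10 methyl 2-[(1S)-2-bromo-3-(3,3-diethoxypropyl)cyclopent-2-en-1-yl]acetate
Product: 11 methyl 2-[(1S)-2-bromo-3-(3-oxopropyl)cyclopent-2-en-1-yl]acetate
Conditions: 1 M HCl (cat.), THF/H2O, rt
Reagents that add atoms: water O
Why: acid-catalysed acetal hydrolysis should free the aldehyde (future C10) without affecting the ester or the bromoalkene.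

Step 6
Reactants: 11 methyl 2-[(1S)-2-bromo-3-(3-oxopropyl)cyclopent-2-en-1-yl]acetate; 12 dimethyl (3-methyl-2-oxobutyl)phosphonate
Product: 13 methyl 2-[(1S)-2-bromo-3-[(3E)-6-methyl-5-oxohept-3-en-1-yl]cyclopent-2-en-1-yl]acetate
Conditions: LiCl, DBU, MeCN, rt
Reagents that add atoms: none
Why: Horner–Wadsworth–Emmons olefination with a β-keto phosphonate under mild LiCl/amine conditions should give the (E)-enone.

Step 7
Reactants: 13 methyl 2-[(1S)-2-bromo-3-[(3E)-6-methyl-5-oxohept-3-en-1-yl]cyclopent-2-en-1-yl]acetate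
Product: 14 methyl 2-[(1S)-2-bromo-3-[(3E)-6-methyl-5-methylidenehept-3-en-1-yl]cyclopent-2-en-1-yl]acetate
Conditions: Ph3PCH3Br, KOtBu, THF, 0 °C → rt
Reagents that add atoms: methyltriphenylphosphonium bromide C[P+](c1ccccc1)(c1ccccc1)c1ccccc1.[Br-]
Why: Wittig methylenation of the enone carbonyl should give the 2-isopropyl-1,3-diene, the ester being much less electrophilic.

Step 8
Reactants: 15 3-(benzyloxy)propanal
Product: 16 2-[(benzyloxy)methyl]prop-2-enal
Conditions: aq CH2O (37 %), pyrrolidine (10 mol %), propanoic acid (10 mol %), iPrOH, 45 °C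
Reagents that add atoms: formaldehyde C=O
Why: amine-catalysed Mannich-type α-methylenation of an aldehyde with formaldehyde.

Step 9
Reactants: 14 methyl 2-[(1S)-2-bromo-3-[(3E)-6-methyl-5-methylidenehept-3-en-1-yl]cyclopent-2-en-1-yl]acetate; 16 2-[(benzyloxy)methyl]prop-2-enal
Product: 17 methyl 2-[(1S)-3-{2-[(1S,6R)-6-[(benzyloxy)methyl]-6-formyl-3-(propan-2-yl)cyclohex-2-en-1-yl]ethyl}-2-bromocyclopent-2-en-1-yl]acetate
Conditions: (R)-3,3-diphenyl-1-(o-tolyl)tetrahydro-1H,3H-pyrrolo[1,2-c][1,3,2]oxazaborole (20 mol %), HNTf2 (18 mol %), CH2Cl2, −78 → −40 °C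
Reagents that add atoms: none
Why: enantioselective Diels–Alder reaction with a cationic chiral oxazaborolidinium Lewis acid: the 1-alkyl and 2-isopropyl groups of the diene both direct C10 to bond to the quaternary carbon C9, the endo-formyl transition state should place CHO cis to the C10 side chain, and the catalyst's face selection sets C9 and C10 independently of the remote C15.

Step 10
Reactants: 17 Diels–Alder adduct
Product: 19 methyl 2-[(1S)-3-[(3R,4R)-4-[(benzyloxy)methyl]-3,4-diformyl-8-methyl-7-oxononyl]-2-bromocyclopent-2-en-1-yl]acetate, via diol 18 (not isolated)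
Conditions: OsO4 (2 mol %), NaIO4, 2,6-lutidine, dioxane/H2O, rt
Reagents that add atoms: sodium periodate [Na+].[O-]I(=O)(=O)=O; water O
Why: Lemieux–Johnson oxidation: the electron-rich trisubstituted ring alkene should be dihydroxylated and cleaved, while the tetrasubstituted bromoalkene is inert to OsO4.

Step 11
Reactants: 19 keto dialdehyde
Product: 21 methyl 2-[(1S)-3-{2-[(1S,5R)-5-[(benzyloxy)methyl]-5-formyl-3-(2-methylpropanoyl)cyclopent-2-en-1-yl]ethyl}-2-bromocyclopent-2-en-1-yl]acetate, via aldol 20 (not isolated)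
Conditions: dibenzylammonium trifluoroacetate (0.3 equiv), toluene, 50 °C
Reagents that add atoms: none
Why: intramolecular aldol condensation (5-enolexo) of the methylene ketone onto the C6 aldehyde should give the 1-acylcyclopentene (ring D); the formyl group on C9 cannot close a ring of reasonable size, and any equilibration at C10 should favour the side chain cis to the smaller formyl group.

Step 12
Reactants: 21 enone aldehyde
Product: 22 methyl 2-[(1S)-3-{2-[5-[(benzyloxy)methyl]-5-(2-methoxyethenyl)-3-(2-methylpropanoyl)cyclopent-2-en-1-yl]ethyl}-2-bromocyclopent-2-en-1-yl]acetate (E/Z mixture)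
Conditions: Ph3P(CH2OMe)Cl, KN(SiMe3)2, THF, −78 → 0 °C
Reagents that add atoms: (methoxymethyl)triphenylphosphonium chloride COC[P+](c1ccccc1)(c1ccccc1)c1ccccc1.[Cl-]
Why: Wittig methoxymethylenation should be selective for the aldehyde over the hindered conjugated ketone and adds C4 as a masked aldehyde.

Step 13
Reactants: 22 enol ether
Product: 24 methyl 2-[(1S)-3-{2-[5-[(benzyloxy)methyl]-2-methyl-7-(2-methylpropanoyl)-2-azabicyclo[3.2.1]oct-3-en-8-yl]ethyl}-2-bromocyclopent-2-en-1-yl]acetate, via amino ketone 23 (not isolated)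
Conditions: MeNH2 (2 M in THF), PPTS (0.2 equiv), 4 Å MS, THF, rt → 55 °C
Reagents that add atoms: methylamine CN
Why: reversible aza-Michael addition of methylamine to the acylcyclopentene, then acid-catalysed condensation of the secondary amine with the enol ether (loss of methanol), should close ring C as the enamine; only the amine cis to the C3 arm can cyclise, which fixes C6, and C7 should equilibrate to the exo isobutyryl epimer (trans to nitrogen).

Step 14
Reactants: 24 bicyclic enamine
Product: 26 methyl 2-[(1S)-3-{2-[5-[(benzyloxy)methyl]-4-formyl-2-methyl-7-(2-methylpropanoyl)-2-azabicyclo[3.2.1]oct-3-en-8-yl]ethyl}-2-bromocyclopent-2-en-1-yl]acetate, via vinamidinium salt 25 (not isolated)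
Conditions: POCl3, DMF, CH2Cl2, 0 °C → rt; then aq K2CO3
Reagents that add atoms: N,N-dimethylformamide CN(C)C=O; water O
Why: Vilsmeier–Haack formylation of the enamine at its β-carbon C3, then hydrolysis of the vinamidinium salt, should give the stable vinylogous formamide and install C2.

Step 15
Reactants: 26 bromoalkenyl vinylogous formamide
Product: 27 tetracyclic amino aldehyde (rings B, C, D, E; C3 quaternary with formyl C2, C4 as CH2–N, C15 with CH2CO2Me)
Conditions: Pd(OAc)2 (10 mol %), PPh3 (20 mol %), HCO2Na (2 equiv), Et4NCl, DMF, 85 °C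
Reagents that add atoms: none
Why: Proposed new method: oxidative addition of the C14–Br bond to zerovalent palladium gives an alkenylpalladium bromide held over ring C by the C10–C11–C12 tether; C–C bond formation at C3, the nucleophilic α-carbon of the vinylogous formamide N5–C4=C3–C2=O (by syn-carbopalladation of C3=C4, or by attack of the enaminal carbon on divalent palladium followed by reductive elimination), leaves a C4–palladium species or iminium ion that has no β-hydrogen and is reduced by formate to the C4H2–N5 unit. The closest known reaction types are the intramolecular reductive Heck cyclisation of alkenyl halides onto trisubstituted alkenes, the palladium-catalysed α-arylation of cyclic enaminones and the dearomatising C3-alkenylation of 3-substituted indoles. Ring E closes in a 7-exo-trig mode. The new quaternary stereocentre C3 is controlled by the bicyclic core: C14 can reach only the face of C3 that is syn to the C10 bridge substituent, so C14 ends axial and the formyl group equatorial on ring C. The step needs bond formation at C3 and not C4, and cyclisation faster than hydrodebromination; the first should be secured by the enamine polarisation and the 7-exo geometry, the second by the pre-organised proximity of C14 and C3.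

Step 16
Reactants: 27 tetracyclic amino aldehyde
Product: 30 pentacyclic methyl cyclopentenecarboxylate (C1=C2; benzyl ether), via lithium aldolate 28 (not isolated), via acetate 29 (not isolated)
Conditions: LiN(SiMe3)2, THF, −78 °C; then Ac2O, −78 → 0 °C; then DBU, rt
Reagents that add atoms: none
Why: intramolecular aldol addition of the ester enolate (the ketone has only hindered tertiary α-hydrogens) to the non-enolisable aldehyde, then acetylation and E1cB elimination (aldol condensation), should close ring A as the conjugated cyclopentene ester.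

Step 17
Reactants: 30 pentacyclic enoate
Product: 31 CNP0152638.1 (target)
Conditions: H2 (1 atm), Pd(OH)2/C, AcOH (2 equiv), MeOH, rt
Reagents that add atoms: none
Why: heterogeneous hydrogenation should add hydrogen to the trisubstituted enoate from the face of ring A that carries C4 and H-15 (the other face is blocked by C9 and C16), setting C1, and should hydrogenolyse the benzyl ether; the tetrasubstituted C13=C14 bond is not expected to be reduced.

## Compound list

1 | 3-ethoxycyclopent-2-en-1-one | CCOC1=CC(=O)CC1 | starting material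
2 | methyl acetate | COC(C)=O | starting material
3 | lithium 3-ethoxy-1-(2-methoxy-2-oxoethyl)cyclopent-2-en-1-olate (racemic) | CCOC1=CC([O-])(CC(=O)OC)CC1.[Li+] | intermediate
4 | methyl 2-(3-oxocyclopent-1-en-1-yl)acetate | COC(=O)CC1=CC(=O)CC1 | intermediate
5 | methyl 2-[(1S)-3-{[diethoxy(methyl)silyl]oxy}cyclopent-2-en-1-yl]acetate | COC(=O)C[C@@H]1CCC(O[Si](C)(OCC)OCC)=C1 | intermediate
6 | methyl 2-[(1S,2S)-2-bromo-3-oxocyclopentyl]acetate | COC(=O)C[C@@H]1CCC(=O)[C@H]1Br | intermediate
7 | methyl 2-[(1S)-2-bromo-3-(trifluoromethanesulfonyloxy)cyclopent-2-en-1-yl]acetate | COC(=O)C[C@@H]1CCC(OS(=O)(=O)C(F)(F)F)=C1Br | intermediate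
8 | 3,3-diethoxyprop-1-ene | C=CC(OCC)OCC | starting material
9 | 9-(3,3-diethoxypropyl)-9-borabicyclo[3.3.1]nonane | CCOC(CCB1C2CCCC1CCC2)OCC | intermediate
10 | methyl 2-[(1S)-2-bromo-3-(3,3-diethoxypropyl)cyclopent-2-en-1-yl]acetate | COC(=O)C[C@@H]1CCC(=C1Br)CCC(OCC)OCC | intermediate
11 | methyl 2-[(1S)-2-bromo-3-(3-oxopropyl)cyclopent-2-en-1-yl]acetate | COC(=O)C[C@@H]1CCC(=C1Br)CCC=O | intermediate
12 | dimethyl (3-methyl-2-oxobutyl)phosphonate | COP(=O)(CC(=O)C(C)C)OC | starting material
13 | methyl 2-[(1S)-2-bromo-3-[(3E)-6-methyl-5-oxohept-3-en-1-yl]cyclopent-2-en-1-yl]acetate | COC(=O)C[C@@H]1CCC(=C1Br)CC/C=C/C(=O)C(C)C | intermediate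
14 | methyl 2-[(1S)-2-bromo-3-[(3E)-6-methyl-5-methylidenehept-3-en-1-yl]cyclopent-2-en-1-yl]acetate | COC(=O)C[C@@H]1CCC(=C1Br)CC/C=C/C(=C)C(C)C | intermediate
15 | 3-(benzyloxy)propanal | O=CCCOCc1ccccc1 | starting material
16 | 2-[(benzyloxy)methyl]prop-2-enal | C=C(C=O)COCc1ccccc1 | intermediate
17 | methyl 2-[(1S)-3-{2-[(1S,6R)-6-[(benzyloxy)methyl]-6-formyl-3-(propan-2-yl)cyclohex-2-en-1-yl]ethyl}-2-bromocyclopent-2-en-1-yl]acetate (formyl cis to the side chain) | COC(=O)C[C@@H]1CCC(=C1Br)CC[C@H]2C=C(C(C)C)CC[C@]2(C=O)COCc3ccccc3 | intermediate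
18 | vicinal diol from syn-dihydroxylation of the cyclohexene bond of 17 (the two new carbinol centres not defined) | COC(=O)C[C@@H]1CCC(=C1Br)CC[C@H]2C(O)C(O)(C(C)C)CC[C@]2(C=O)COCc3ccccc3 | intermediate
19 | methyl 2-[(1S)-3-[(3R,4R)-4-[(benzyloxy)methyl]-3,4-diformyl-8-methyl-7-oxononyl]-2-bromocyclopent-2-en-1-yl]acetate | COC(=O)C[C@@H]1CCC(=C1Br)CC[C@@H](C=O)[C@@](C=O)(COCc2ccccc2)CCC(=O)C(C)C | intermediate
20 | β-hydroxy ketone from ring closure C7 to C6 of 19 (carbinol and C7 centres not defined) | COC(=O)C[C@@H]1CCC(=C1Br)CC[C@H]2C(O)C(C(=O)C(C)C)C[C@]2(C=O)COCc3ccccc3 | intermediate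
21 | methyl 2-[(1S)-3-{2-[(1S,5R)-5-[(benzyloxy)methyl]-5-formyl-3-(2-methylpropanoyl)cyclopent-2-en-1-yl]ethyl}-2-bromocyclopent-2-en-1-yl]acetate | COC(=O)C[C@@H]1CCC(=C1Br)CC[C@H]2C=C(C(=O)C(C)C)C[C@]2(C=O)COCc3ccccc3 | intermediate
22 | methyl 2-[(1S)-3-{2-[5-[(benzyloxy)methyl]-5-(2-methoxyethenyl)-3-(2-methylpropanoyl)cyclopent-2-en-1-yl]ethyl}-2-bromocyclopent-2-en-1-yl]acetate (E/Z mixture; ring stereocentres as in 21) | COC(=O)C[C@@H]1CCC(=C1Br)CC[C@H]2C=C(C(=O)C(C)C)C[C@]2(C=COC)COCc3ccccc3 | intermediate
23 | methylamine adduct of 22 at C6 (nitrogen cis to the enol ether arm and to the C10 chain, isobutyryl trans to nitrogen) | COC(=O)C[C@@H]1CCC(=C1Br)CC[C@H]2[C@@H](NC)[C@H](C(=O)C(C)C)C[C@]2(C=COC)COCc3ccccc3 | intermediate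
24 | methyl 2-[(1S)-3-{2-[5-[(benzyloxy)methyl]-2-methyl-7-(2-methylpropanoyl)-2-azabicyclo[3.2.1]oct-3-en-8-yl]ethyl}-2-bromocyclopent-2-en-1-yl]acetate (isobutyryl exo, 8-substituent syn to the N2–C3=C4 bridge) | COC(=O)C[C@@H]1CCC(=C1Br)CC[C@H]2[C@H]3N(C)C=C[C@]2(COCc4ccccc4)C[C@H]3C(=O)C(C)C | intermediate
25 | vinamidinium dichlorophosphate: 24 carrying CH=N+Me2 on C3 | COC(=O)C[C@@H]1CCC(=C1Br)CC[C@H]2[C@H]3N(C)C=C(C=[N+](C)C)[C@]2(COCc4ccccc4)C[C@H]3C(=O)C(C)C.[O-]P(=O)(Cl)Cl | intermediate
26 | methyl 2-[(1S)-3-{2-[5-[(benzyloxy)methyl]-4-formyl-2-methyl-7-(2-methylpropanoyl)-2-azabicyclo[3.2.1]oct-3-en-8-yl]ethyl}-2-bromocyclopent-2-en-1-yl]acetate (stereocentres as in 24) | COC(=O)C[C@@H]1CCC(=C1Br)CC[C@H]2[C@H]3N(C)C=C(C=O)[C@]2(COCc4ccccc4)C[C@H]3C(=O)C(C)C | intermediate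
27 | tetracyclic amino aldehyde: rings B, C, D and E closed, C3 quaternary carrying the formyl group (C2), C4 as CH2, C15 carrying CH2CO2Me, C9 carrying CH2OBn; C3, C6, C7, C9, C10, C15 as in the target | COC(=O)C[C@@H]1CCC2=C1[C@]3(C=O)CN(C)[C@H]4[C@H](C(=O)C(C)C)C[C@]3(COCc5ccccc5)[C@H]4CC2 | intermediate
28 | lithium aldolate from C1–C2 ring closure of 27 (C1 and C2 centres not defined) | COC(=O)C1C([O-])[C@@]23CN(C)[C@H]4[C@H](C(=O)C(C)C)C[C@]2(COCc5ccccc5)[C@H]4CCC2=C3[C@H]1CC2.[Li+] | intermediate
29 | β-acetoxy ester from 28 (C1 and C2 centres not defined) | COC(=O)C1C(OC(C)=O)[C@@]23CN(C)[C@H]4[C@H](C(=O)C(C)C)C[C@]2(COCc5ccccc5)[C@H]4CCC2=C3[C@H]1CC2 | intermediate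
30 | O-benzyl 1,2-didehydro derivative of the target (pentacyclic methyl cyclopentenecarboxylate, C1=C2) | COC(=O)C1=C[C@@]23CN(C)[C@H]4[C@H](C(=O)C(C)C)C[C@]2(COCc5ccccc5)[C@H]4CCC2=C3[C@H]1CC2 | intermediate
31 | CNP0152638.1 | COC(=O)[C@H]1C[C@@]23CN(C)[C@H]4[C@H](C(=O)C(C)C)C[C@]2(CO)[C@H]4CCC2=C3[C@H]1CC2 | target

Total step count: 17. Longest linear sequence: 16 steps (steps 1–7 and 9–17; step 8 is a one-step side branch).

## Steps most likely to fail

Step 15 (the labelled key step). What may go wrong: reduction of the alkenylpalladium intermediate by formate before cyclisation (hydrodebromination), bond formation at C4 in place of C3, or loss of the formyl group from the transient α-formyl iminium ion. The fallback uses a known radical reaction in place of palladium. It sets out from 26: slow addition of Bu3SnH with AIBN in benzene at 80 °C should generate the C14 alkenyl radical, which adds 7-exo to C3 of the vinylogous formamide (as known for aryl and alkenyl radicals on enaminones). The resulting α-amino radical at C4 takes up hydrogen, and the route is rejoined at 27. No new compound is made on this way (F0).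

Step 4. What may go wrong: loss of site selectivity, with oxidative addition at the C14–Br bond competing with the C13–OTf bond, or protodeboronation of the alkylborane. The fallback avoids the bis-electrophile altogether and sets out from 1:
- Stork–Danheiser addition of (3,3-diethoxypropyl)magnesium bromide, with a buffered acidic work-up, should give 3-(3,3-diethoxypropyl)cyclopent-2-en-1-one F1.
- Bromination and dehydrobromination (Br2, then Et3N, CH2Cl2) should give 2-bromo-3-(3,3-diethoxypropyl)cyclopent-2-en-1-one F2.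
- Horner–Wadsworth–Emmons olefination with trimethyl phosphonoacetate (NaH, THF) should give methyl 2-[2-bromo-3-(3,3-diethoxypropyl)cyclopent-2-en-1-ylidene]acetate F3.
- Copper hydride-catalysed asymmetric 1,4-reduction of this exocyclic enoate (same ligand class as in step 2) should set C15 and rejoin the route at 10.

Step 16. What may go wrong: enolisation of the isobutyryl ketone in place of the ester, retro-aldol cleavage before the elimination, or slow addition to the hindered neopentyl aldehyde. The fallback replaces the aldol condensation by a Dieckmann condensation and sets out from 27: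
- Pinnick oxidation (NaClO2, NaH2PO4, 2-methylbut-2-ene) and methylation (Me3SiCHN2) should give the C3 methyl ester analogue of 27 F4.
- Dieckmann condensation (KOtBu, THF) of the C1 ester enolate onto this ester, driven by the stabilised product enolate, should give the ring A β-keto ester F5.
- Triflation (NaH, PhNTf2) should give the ring A enol triflate F6.
- Palladium-catalysed formate reduction (Pd(OAc)2, PPh3, HCO2H, Bu3N, DMF) should remove the triflate and rejoin the route at 30.

## Further compounds

F0 | step 15 | none | none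
F1 | step 4 | 3-(3,3-diethoxypropyl)cyclopent-2-en-1-one | CCOC(CCC1=CC(=O)CC1)OCC
F2 | step 4 | 2-bromo-3-(3,3-diethoxypropyl)cyclopent-2-en-1-one | CCOC(CCC1=C(Br)C(=O)CC1)OCC
F3 | step 4 | methyl 2-[2-bromo-3-(3,3-diethoxypropyl)cyclopent-2-en-1-ylidene]acetate (E/Z mixture) | CCOC(CCC1=C(Br)C(=CC(=O)OC)CC1)OCC
F4 | step 16 | C3 methyl ester analogue of 27 (formyl group oxidised to CO2Me) | COC(=O)C[C@@H]1CCC2=C1[C@]3(C(=O)OC)CN(C)[C@H]4[C@H](C(=O)C(C)C)C[C@]3(COCc5ccccc5)[C@H]4CC2
F5 | step 16 | ring A β-keto ester (C2 ketone, C1 carrying CO2Me; C1 not defined) | COC(=O)C1C(=O)[C@@]23CN(C)[C@H]4[C@H](C(=O)C(C)C)C[C@]2(COCc5ccccc5)[C@H]4CCC2=C3[C@H]1CC2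
F6 | step 16 | ring A enol triflate (C1=C2–OTf) | COC(=O)C1=C(OS(=O)(=O)C(F)(F)F)[C@@]23CN(C)[C@H]4[C@H](C(=O)C(C)C)C[C@]2(COCc5ccccc5)[C@H]4CCC2=C3[C@H]1CC2
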